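## Retrosynthetic overview

Target locants: C1 lactone carbonyl, O2, C3 (syringyl carbon), C3a, C4 (CH2), O5, C6 (guaiacyl carbon), C6a.

1. The tetrahydrofuran ring is closed last, by acid-mediated C6–O5 bond formation (benzylic cation, aryl ends exo) from a butyrolactone carrying CH2OH and ArCH(OH) on the same face.
2. That lactone comes from acyl transfer (translactonisation) of a trans-3,4-disubstituted butyrolactone closed on the CH2–O oxygen.
3. The key C6a–C6 bond is an intermolecular aldol addition of the lithium enolate of a β-substituted butyrolactone to O-silyl vanillin.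
4. The β-substituted butyrolactone comes from an Evans syn-aldol (C3–C3a bond, sets absolute configuration) of an N-pent-4-enoyl oxazolidinone with O-silyl syringaldehyde, then auxiliary reduction, alkene cleavage and lactol oxidation.
5. Ring order: butyrolactone on CH2–O first, then the lactone moves to the benzylic oxygen, then the tetrahydrofuran.

Assumption: substrates and skeleton-building fragments are numbered; protecting-group, base and redox reagents appear only on the Conditions and Reagents lines.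

## Route

Step 1
Reactants: 1 syringaldehyde
Product: 2 4-(tert-butyldimethylsilyloxy)-3,5-dimethoxybenzaldehyde
Conditions: TBSCl, imidazole, DMF, rt
Reagents that add atoms: tert-butyldimethylsilyl chloride (TBSCl), CC(C)(C)[Si](C)(C)Cl
Why: Standard phenol silylation gives an ether that survives the enolate, hydride and oxidation steps and is removed by fluoride at the end.

Step 2
Reactants: 3 (S)-4-benzyloxazolidin-2-one; 4 pent-4-enoyl chloride
Product: 6 (S)-4-benzyl-3-(pent-4-enoyl)oxazolidin-2-one, via lithium oxazolidinonide 5 (not isolated)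
Conditions: n-BuLi, THF, −78 °C; then 4, −78 → 0 °C
Reagents that add atoms: none
Why: N-acylation of the lithiated oxazolidinone with an acid chloride is the standard loading of an Evans auxiliary.

Step 3
Reactants: 6 (S)-4-benzyl-3-(pent-4-enoyl)oxazolidin-2-one; 2 4-(tert-butyldimethylsilyloxy)-3,5-dimethoxybenzaldehyde
Product: 8 (S)-4-benzyl-3-[(S)-2-{(S)-[4-(tert-butyldimethylsilyloxy)-3,5-dimethoxyphenyl](hydroxy)methyl}pent-4-enoyl]oxazolidin-2-one, via Z-dibutylboron enolate 7 (not isolated)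
Conditions: Bu2BOTf (1.2 equiv), i-Pr2NEt (1.4 equiv), CH2Cl2, 0 °C; then 2, −78 → 0 °C; pH 7 buffer, MeOH, 30% H2O2, 0 °C
Reagents that add atoms: none
Why: In this Evans syn-aldol reaction the Z-boron enolate reacts through a Zimmerman–Traxler chair on the face away from the benzyl group, so the (S)-auxiliary sets the carbinol carbon (future C3, S) and the adjacent carbon (future C3a) together.

Step 4
Reactants: 8 the syn-aldol adduct
Product: 9 (S)-4-benzyl-3-[(S)-2-{(S)-(tert-butyldimethylsilyloxy)[4-(tert-butyldimethylsilyloxy)-3,5-dimethoxyphenyl]methyl}pent-4-enoyl]oxazolidin-2-one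
Conditions: TBSOTf, 2,6-lutidine, CH2Cl2, −78 → 0 °C
Reagents that add atoms: tert-butyldimethylsilyl triflate (TBSOTf), CC(C)(C)[Si](C)(C)OS(=O)(=O)C(F)(F)F
Why: Silyl triflate with a hindered base silylates the secondary aldol hydroxyl without retro-aldol cleavage, and the ether keeps this oxygen out of the later lactol and lactone formation.

Step 5
Reactants: 9 the silylated aldol adduct
Product: 10 (R)-2-{(S)-(tert-butyldimethylsilyloxy)[4-(tert-butyldimethylsilyloxy)-3,5-dimethoxyphenyl]methyl}pent-4-en-1-ol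
Conditions: LiBH4, H2O (1.1 equiv), Et2O, 0 °C
Reagents that add atoms: none
Why: Reductive auxiliary cleavage, in which the borohydride attacks the exocyclic imide carbonyl, gives the primary alcohol without touching either stereocentre and returns the oxazolidinone.

Step 6
Reactants: 10 the pentenol
Product: 12 (4R)-4-{(S)-(tert-butyldimethylsilyloxy)[4-(tert-butyldimethylsilyloxy)-3,5-dimethoxyphenyl]methyl}tetrahydrofuran-2-ol (lactol; both anomers), via hydroxy aldehyde 11 (not isolated)
Conditions: OsO4 (2 mol %), NaIO4 (4 equiv), 2,6-lutidine, dioxane/H2O 3:1, rt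
Reagents that add atoms: OsO4, O=[Os](=O)(=O)=O (delivers the new oxygen; reoxidised by NaIO4, [Na+].[O-]I(=O)(=O)=O)
Why: Lemieux–Johnson oxidative cleavage of the terminal alkene gives an aldehyde that the γ-hydroxyl traps at once as the five-membered lactol, while the arene and silyl ethers are inert.

Step 7
Reactants: 12 the lactol
Product: 13 (R)-4-{(S)-(tert-butyldimethylsilyloxy)[4-(tert-butyldimethylsilyloxy)-3,5-dimethoxyphenyl]methyl}dihydrofuran-2(3H)-one
Conditions: TEMPO (0.2 equiv), PhI(OAc)2 (2.5 equiv), CH2Cl2, rt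
Reagents that add atoms: none
Why: Oxoammonium (TEMPO) oxidation of the cyclic hemiacetal gives the γ-lactone under near-neutral conditions that spare silyl ethers and the electron-rich arene.

Step 8
Reactants: 14 vanillin
Product: 15 4-(tert-butyldimethylsilyloxy)-3-methoxybenzaldehyde
Conditions: TBSCl, imidazole, DMF, rt
Reagents that add atoms: tert-butyldimethylsilyl chloride (TBSCl), CC(C)(C)[Si](C)(C)Cl
Why: Phenol silylation as in step 1, so the aldehyde tolerates the lithium enolate and both phenols are freed in one fluoride step.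

Step 9
Reactants: 13 the β-substituted butyrolactone; 15 4-(tert-butyldimethylsilyloxy)-3-methoxybenzaldehyde
Product: 17 (3S,4R)-3-{[4-(tert-butyldimethylsilyloxy)-3-methoxyphenyl](hydroxy)methyl}-4-{(S)-(tert-butyldimethylsilyloxy)[4-(tert-butyldimethylsilyloxy)-3,5-dimethoxyphenyl]methyl}dihydrofuran-2(3H)-one (both carbinol epimers), via lithium enolate 16 (not isolated)
Conditions: LiN(i-Pr)2 (1.1 equiv), THF, −78 °C, 45 min; then 15, −78 °C, 1 h; AcOH in THF, −78 °C
Reagents that add atoms: none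
Why: This intermolecular aldol addition joins the two aryl fragments, and the bulky β-substituent directs the aldehyde to the opposite enolate face so the new ring stereocentre is trans (3S), while the carbinol carbon forms as a mixture that step 11 resets.

Step 10
Reactants: 17 the trans aldol adduct
Product: 19 (3S,4R,5S)-5-(4-hydroxy-3,5-dimethoxyphenyl)-3-[hydroxy(4-hydroxy-3-methoxyphenyl)methyl]-4-(hydroxymethyl)dihydrofuran-2(3H)-one (both carbinol epimers), via desilylated hydroxy lactone 18 (not isolated)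
Conditions: Bu4NF (3.5 equiv), AcOH (3.5 equiv), THF, 0 °C → rt
Reagents that add atoms: none
Why: Buffered fluoride removes all three silyl groups, and the freed secondary benzylic hydroxyl then translactonises onto the carbonyl, which places CH2OH and the hydroxybenzyl group cis on the new lactone without breaking any bond to a stereocentre.

Step 11
Reactants: 19 the translactonised triol
Product: 20 (3S,3aR,6S,6aS)-3-(4-hydroxy-3,5-dimethoxyphenyl)-6-(4-hydroxy-3-methoxyphenyl)tetrahydro-1H,3H-furo[3,4-c]furan-1-one (target)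
Conditions: 2 M aq HCl/THF 1:5, rt
Reagents that add atoms: none
Why: Acid ionises the p-hydroxybenzylic alcohol to a stabilised cation that the cis primary hydroxyl captures (SN1 cycloetherification), closing the cis-fused tetrahydrofuran with the aryl on the convex face (6S) from either carbinol epimer under thermodynamic control.

## Compound list

1 | syringaldehyde (4-hydroxy-3,5-dimethoxybenzaldehyde) | COc1cc(C=O)cc(OC)c1O | starting material
2 | 4-(tert-butyldimethylsilyloxy)-3,5-dimethoxybenzaldehyde | COc1cc(C=O)cc(OC)c1O[Si](C)(C)C(C)(C)C | intermediate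
3 | (S)-4-benzyloxazolidin-2-one | O=C1N[C@@H](Cc2ccccc2)CO1 | starting material
4 | pent-4-enoyl chloride | C=CCCC(=O)Cl | starting material
5 | lithium (S)-4-benzyl-2-oxooxazolidin-3-ide | [Li]N1[C@@H](Cc2ccccc2)COC1=O | intermediate (not isolated)
6 | (S)-4-benzyl-3-(pent-4-enoyl)oxazolidin-2-one | C=CCCC(=O)N1[C@@H](Cc2ccccc2)COC1=O | intermediate
7 | (S)-4-benzyl-3-[(Z)-1-(dibutylboranyloxy)penta-1,4-dien-1-yl]oxazolidin-2-one | CCCCB(CCCC)O/C(=C\CC=C)N1[C@@H](Cc2ccccc2)COC1=O | intermediate (not isolated)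
8 | (S)-4-benzyl-3-[(S)-2-{(S)-[4-(tert-butyldimethylsilyloxy)-3,5-dimethoxyphenyl](hydroxy)methyl}pent-4-enoyl]oxazolidin-2-one | C=CC[C@H](C(=O)N1[C@@H](Cc2ccccc2)COC1=O)[C@H](O)c1cc(OC)c(O[Si](C)(C)C(C)(C)C)c(OC)c1 | intermediate
9 | (S)-4-benzyl-3-[(S)-2-{(S)-(tert-butyldimethylsilyloxy)[4-(tert-butyldimethylsilyloxy)-3,5-dimethoxyphenyl]methyl}pent-4-enoyl]oxazolidin-2-one | C=CC[C@H](C(=O)N1[C@@H](Cc2ccccc2)COC1=O)[C@H](O[Si](C)(C)C(C)(C)C)c1cc(OC)c(O[Si](C)(C)C(C)(C)C)c(OC)c1 | intermediate
10 | (R)-2-{(S)-(tert-butyldimethylsilyloxy)[4-(tert-butyldimethylsilyloxy)-3,5-dimethoxyphenyl]methyl}pent-4-en-1-ol | C=CC[C@H](CO)[C@H](O[Si](C)(C)C(C)(C)C)c1cc(OC)c(O[Si](C)(C)C(C)(C)C)c(OC)c1 | intermediate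
11 | (3R,4S)-4-(tert-butyldimethylsilyloxy)-4-[4-(tert-butyldimethylsilyloxy)-3,5-dimethoxyphenyl]-3-(hydroxymethyl)butanal | O=CC[C@H](CO)[C@H](O[Si](C)(C)C(C)(C)C)c1cc(OC)c(O[Si](C)(C)C(C)(C)C)c(OC)c1 | intermediate (not isolated)
12 | (4R)-4-{(S)-(tert-butyldimethylsilyloxy)[4-(tert-butyldimethylsilyloxy)-3,5-dimethoxyphenyl]methyl}tetrahydrofuran-2-ol (anomer mixture) | OC1C[C@@H]([C@H](O[Si](C)(C)C(C)(C)C)c2cc(OC)c(O[Si](C)(C)C(C)(C)C)c(OC)c2)CO1 | intermediate
13 | (R)-4-{(S)-(tert-butyldimethylsilyloxy)[4-(tert-butyldimethylsilyloxy)-3,5-dimethoxyphenyl]methyl}dihydrofuran-2(3H)-one | O=C1C[C@@H]([C@H](O[Si](C)(C)C(C)(C)C)c2cc(OC)c(O[Si](C)(C)C(C)(C)C)c(OC)c2)CO1 | intermediate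
14 | vanillin (4-hydroxy-3-methoxybenzaldehyde) | COc1cc(C=O)ccc1O | starting material
15 | 4-(tert-butyldimethylsilyloxy)-3-methoxybenzaldehyde | COc1cc(C=O)ccc1O[Si](C)(C)C(C)(C)C | intermediate
16 | lithium (R)-4-{(S)-(tert-butyldimethylsilyloxy)[4-(tert-butyldimethylsilyloxy)-3,5-dimethoxyphenyl]methyl}-4,5-dihydrofuran-2-olate | [Li]OC1=C[C@@H]([C@H](O[Si](C)(C)C(C)(C)C)c2cc(OC)c(O[Si](C)(C)C(C)(C)C)c(OC)c2)CO1 | intermediate (not isolated)
17 | (3S,4R)-3-{[4-(tert-butyldimethylsilyloxy)-3-methoxyphenyl](hydroxy)methyl}-4-{(S)-(tert-butyldimethylsilyloxy)[4-(tert-butyldimethylsilyloxy)-3,5-dimethoxyphenyl]methyl}dihydrofuran-2(3H)-one (carbinol carbon: both epimers) | O=C1[C@H](C(O)c2ccc(O[Si](C)(C)C(C)(C)C)c(OC)c2)[C@@H]([C@H](O[Si](C)(C)C(C)(C)C)c2cc(OC)c(O[Si](C)(C)C(C)(C)C)c(OC)c2)CO1 | intermediate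
18 | (3S,4R)-3-[hydroxy(4-hydroxy-3-methoxyphenyl)methyl]-4-[(S)-hydroxy(4-hydroxy-3,5-dimethoxyphenyl)methyl]dihydrofuran-2(3H)-one (carbinol carbon at C3 side chain: both epimers) | O=C1[C@H](C(O)c2ccc(O)c(OC)c2)[C@@H]([C@H](O)c2cc(OC)c(O)c(OC)c2)CO1 | intermediate (not isolated)
19 | (3S,4R,5S)-5-(4-hydroxy-3,5-dimethoxyphenyl)-3-[hydroxy(4-hydroxy-3-methoxyphenyl)methyl]-4-(hydroxymethyl)dihydrofuran-2(3H)-one (carbinol carbon: both epimers) | O=C1O[C@H](c2cc(OC)c(O)c(OC)c2)[C@@H](CO)[C@H]1C(O)c1ccc(O)c(OC)c1 | intermediate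
20 | (3S,3aR,6S,6aS)-3-(4-hydroxy-3,5-dimethoxyphenyl)-6-(4-hydroxy-3-methoxyphenyl)tetrahydro-1H,3H-furo[3,4-c]furan-1-one | COc1cc([C@H]2OC[C@H]3[C@@H]2C(=O)O[C@@H]3c2cc(OC)c(O)c(OC)c2)ccc1O | target

## Step count and risks

Total steps: 11. Longest linear sequence: 9 steps (from 3 and 4 through steps 2, 3, 4, 5, 6, 7, 9, 10, 11; the two aldehyde protections are side branches).

**Step 9 (lactone enolate aldol).** The lithium aldolate of an electron-rich aryl aldehyde can revert, so conversion may be poor. The fallback sets out from 13 and replaces the aldol by a crossed Claisen condensation followed by reduction. Methyl vanillate is silylated (TBSCl, imidazole, DMF) to methyl 4-(tert-butyldimethylsilyloxy)-3-methoxybenzoate F1. Lactone 13 is deprotonated with LiN(SiMe3)2 (2.2 equiv, THF, −78 °C) and acylated with F1 (−78 → 0 °C). This gives (3S,4R)-3-[4-(tert-butyldimethylsilyloxy)-3-methoxybenzoyl]-4-{(S)-(tert-butyldimethylsilyloxy)[4-(tert-butyldimethylsilyloxy)-3,5-dimethoxyphenyl]methyl}dihydrofuran-2(3H)-one F2, which is driven forward by its stable enolate and settles as the trans isomer. Reduction of the ketone with NaBH4, CeCl3·7H2O in MeOH/THF at −40 °C gives the carbinol epimers, and the route is rejoined at 17.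

**Step 10 (global desilylation and acyl transfer).** The β-hydroxy lactone with free phenols may suffer retro-aldol or quinone-methide side reactions under fluoride, and translactonisation may be incomplete. Any remaining 18 should still converge in step 11, because aqueous acid also catalyses the acyl transfer. The fallback sets out from 17 and reverses the order of events. Treatment with 2 M aq HCl/THF (1:4, rt → 40 °C) cleaves only the alkyl silyl ether, and the same acid drives translactonisation and ring closure with both phenols still silylated. The product is (3S,3aR,6S,6aS)-3-[4-(tert-butyldimethylsilyloxy)-3,5-dimethoxyphenyl]-6-[4-(tert-butyldimethylsilyloxy)-3-methoxyphenyl]tetrahydro-1H,3H-furo[3,4-c]furan-1-one F3. Fluoride (Bu4NF, AcOH, THF, 0 °C) is then used only on this robust bicycle, and the route is rejoined at 20.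

**Step 5 (reductive removal of the auxiliary).** An α-branched β-silyloxy imide is hindered and may react slowly or open the oxazolidinone ring instead. The fallback sets out from 8 and reduces before silylating. LiBH4 (H2O, Et2O, 0 °C) on the free aldol adduct gives (1S,2R)-2-allyl-1-[4-(tert-butyldimethylsilyloxy)-3,5-dimethoxyphenyl]propane-1,3-diol F4. Bis-silylation (TBSOTf 2.4 equiv, 2,6-lutidine, CH2Cl2, −78 → 0 °C) gives tert-butyl{[(R)-2-{(S)-(tert-butyldimethylsilyloxy)[4-(tert-butyldimethylsilyloxy)-3,5-dimethoxyphenyl]methyl}pent-4-en-1-yl]oxy}dimethylsilane F5. Selective cleavage of the primary silyl ether (camphorsulfonic acid 0.1 equiv, MeOH/CH2Cl2 1:1, 0 °C) rejoins the route at 10.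

## Further compounds

F1 | step 9 | methyl 4-(tert-butyldimethylsilyloxy)-3-methoxybenzoate | COC(=O)c1ccc(O[Si](C)(C)C(C)(C)C)c(OC)c1
F2 | step 9 | (3S,4R)-3-[4-(tert-butyldimethylsilyloxy)-3-methoxybenzoyl]-4-{(S)-(tert-butyldimethylsilyloxy)[4-(tert-butyldimethylsilyloxy)-3,5-dimethoxyphenyl]methyl}dihydrofuran-2(3H)-one | O=C1[C@H](C(=O)c2ccc(O[Si](C)(C)C(C)(C)C)c(OC)c2)[C@@H]([C@H](O[Si](C)(C)C(C)(C)C)c2cc(OC)c(O[Si](C)(C)C(C)(C)C)c(OC)c2)CO1
F3 | step 10 | (3S,3aR,6S,6aS)-3-[4-(tert-butyldimethylsilyloxy)-3,5-dimethoxyphenyl]-6-[4-(tert-butyldimethylsilyloxy)-3-methoxyphenyl]tetrahydro-1H,3H-furo[3,4-c]furan-1-one | COc1cc([C@H]2OC[C@H]3[C@@H]2C(=O)O[C@@H]3c2cc(OC)c(O[Si](C)(C)C(C)(C)C)c(OC)c2)ccc1O[Si](C)(C)C(C)(C)C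
F4 | step 5 | (1S,2R)-2-allyl-1-[4-(tert-butyldimethylsilyloxy)-3,5-dimethoxyphenyl]propane-1,3-diol | C=CC[C@H](CO)[C@H](O)c1cc(OC)c(O[Si](C)(C)C(C)(C)C)c(OC)c1
F5 | step 5 | tert-butyl{[(R)-2-{(S)-(tert-butyldimethylsilyloxy)[4-(tert-butyldimethylsilyloxy)-3,5-dimethoxyphenyl]methyl}pent-4-en-1-yl]oxy}dimethylsilane | C=CC[C@H](CO[Si](C)(C)C(C)(C)C)[C@H](O[Si](C)(C)C(C)(C)C)c1cc(OC)c(O[Si](C)(C)C(C)(C)C)c(OC)c1
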